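Ring B is not coupled to ring A but built on the ring A oxygen. The feature used is the meta pair of oxygens on C4' and C6' of ring B, with C6' bonded to the ether carbon C1'. Read backwards, C6'–C1' is the carbonyl and alpha carbon of an acetate ester already attached through oxygen to C2 of ring A, and C4'–C5' is a methyl ketone. Everything rests on the C5'–C6' disconnection. One intramolecular Claisen condensation closes ring B and aromatises it to the 4',6'-resorcinol. The precursor is the open chain MeO2C(C6')–C1'H(OAr)–C2'(CH2OSi)=C3'H–C4'(=O)–C5'H3, whose ring A phenol at C6 is deliberately left free.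

Key step: step 6

Locants: ring A is C1 (CO2Me), C2 (ether O), C3 (H), C4 (CH3), C5 (prenyl), C6 (OH). Ring B is C1' (ether), C2' (CH2OH), C3' (H), C4' (OMe), C5' (H), C6' (OMe). Open-chain compounds carry the ring B locants.

Assumption: the target is achiral. C1' is a stereocentre only in 11, 12 and 13, which are racemic, and it is erased on aromatisation. Compound 12 is drawn as the Z alkene. The E isomer or the C1'=C2' tautomer would serve equally, because all give the same dienolate in step 6.

Design remarks:
- **Free C6 phenol, protection of the benzoate.** The phenol is deprotonated first in steps 4 and 6. Its phenoxide makes the neighbouring benzoate a poor electrophile for the C1' carbanion, which could otherwise reach it through a five-membered ring. It also makes ring A too electron-rich for a Smiles migration.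
- **Free C6 phenol, protecting groups.** No acetal protecting group has to survive TiCl4 or be removed with acid next to the prenyl group. Two steps are saved.
- **Price of this design.** Step 7 needs a chemoselective methylation. It is secured by chelation and double ortho substitution of the C6 phenol.
- **NaOMe in MeOH for step 6.** Every ester exchange is degenerate and lactonisation stays reversible.

Step 1
Reactants: 1 methyl 2,6-dihydroxy-4-methylbenzoate; 2 prenyl bromide (1-bromo-3-methylbut-2-ene)
Product: 3 methyl 2,6-dihydroxy-4-methyl-3-(3-methylbut-2-enyl)benzoate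
Conditions: NaH (1.05 equiv), 2 (1.0 equiv), toluene, 0 °C to rt
Reagents that add atoms: none
Why: Ortho C-alkylation of a sodium phenoxide kept as a tight ion pair in a non-polar solvent (SN2 at the primary carbon of 2, so the prenyl unit stays linear); the two nucleophilic ring carbons of 1 are equivalent by symmetry and each is ortho to one oxygen and para to the other, so only one mono-C-prenyl isomer can form.

Step 2
Reactants: 3 methyl 2,6-dihydroxy-4-methyl-3-(3-methylbut-2-enyl)benzoate; 4 methyl bromoacetate
Product: 5 methyl 6-hydroxy-2-(2-methoxy-2-oxoethoxy)-4-methyl-5-(3-methylbut-2-enyl)benzoate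
Conditions: K2CO3 (1.1 equiv), 4 (1.05 equiv), acetone, rt to 40 °C
Reagents that add atoms: none
Why: Williamson ether synthesis: the phenol next to the free ring CH is the more acidic and more accessible one, whereas the phenol wedged between prenyl and ester reacts slowly and, once its partner is alkylated, is tied up in a hydrogen bond to the ester carbonyl, which also holds back a second alkylation.

Step 3
Reactants: 6 tert-butyldimethyl(prop-2-ynyloxy)silane (commercial)
Product: 9 5-(tert-butyldimethylsilyloxy)pent-3-yn-2-one, via lithium acetylide 7 (not isolated), via lithium hemiaminal adduct 8 (not isolated)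
Conditions: n-BuLi, THF, −78 °C; MeC(O)N(OMe)Me, −78 to 0 °C; aq. NH4Cl
Reagents that add atoms: N-methoxy-N-methylacetamide, CC(=O)N(C)OC
Why: Weinreb ketone synthesis: acetylide 7 is acylated only once because the chelated adduct 8 does not collapse to the ketone before the quench, so no tertiary alcohol can form.

Step 4
Reactants: 5 methyl 6-hydroxy-2-(2-methoxy-2-oxoethoxy)-4-methyl-5-(3-methylbut-2-enyl)benzoate
Product: 10 methyl 2-{[(Z)-2-methoxy-2-(trimethylsilyloxy)ethenyl]oxy}-4-methyl-5-(3-methylbut-2-enyl)-6-(trimethylsilyloxy)benzoate
Conditions: Me3SiCl (3 equiv), then LiN(SiMe3)2 (2.2 equiv), THF, −78 to 0 °C; concentrate, pentane, filter under Ar; used crude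
Reagents that add atoms: chlorotrimethylsilane, C[Si](C)(C)Cl
Why: Kinetic enolisation with in situ silyl trapping, as used to set up Ireland–Claisen rearrangements of alkoxyacetates: the first equivalent of base makes the C6 phenoxide, which lowers the electrophilicity of the neighbouring benzoate, and the lithium-chelated Z enolate made by the second is silylated at −78 °C before it can close onto that benzoate in a Dieckmann fashion.

Step 5
Reactants: 10 silyl ketene acetal from step 4; 9 5-(tert-butyldimethylsilyloxy)pent-3-yn-2-one
Product: 12 methyl 2-{[(Z)-3-(tert-butyldimethylsilyloxymethyl)-1-methoxy-1,5-dioxohex-3-en-2-yl]oxy}-6-hydroxy-4-methyl-5-(3-methylbut-2-enyl)benzoate (racemic), via trichlorotitanium allenolate 11 (not isolated)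
Conditions: 9, TiCl4 (1.1 equiv), CH2Cl2, −78 °C; then 10, −78 °C; sat. aq. NaHCO3
Reagents that add atoms: none
Why: Mukaiyama–Michael addition: the soft ketene acetal carbon C1' attacks the TiCl4-activated ynone at its beta alkyne carbon C2', allenolate 11 is protonated at C3' on the quench from the side of the smaller CH2OSi group, which places C4' cis to C1' (Z), the aryl OSiMe3 group hydrolyses on work-up, and C1' arises racemic, which is harmless because step 6 erases it.

Step 6
Reactants: 12 open-chain aryloxy keto ester from step 5
Product: 14 methyl 2-[2-(tert-butyldimethylsilyloxymethyl)-4,6-dihydroxyphenoxy]-6-hydroxy-4-methyl-5-(3-methylbut-2-enyl)benzoate, via cyclohexenedione 13 (not isolated)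
Conditions: NaOMe (4 equiv), dry degassed MeOH (0.02 M), Ar, rt to 60 °C; AcOH, 0 °C
Reagents that add atoms: none
Why: NaOMe first stores 12 as the C6 phenoxide and the C1' dienolate, in which rotation about C2'–C3' scrambles the alkene geometry; the small equilibrium share that keeps hydrogen on C1' and is enolised at the methyl carbon C5' adds, from the isomer with C1' and C4' cis, to ester carbon C6', methoxide leaves, and dione 13 sheds its C1' hydrogen to give the resorcinolate of 14, whose formation makes the sequence irreversible. The closest known reaction type is the alkoxide-mediated intramolecular Claisen (Dieckmann-type) condensation of 5-oxo esters to cyclohexane-1,3-diones, together with the Michael–Dieckmann annulations of acetylenic carbonyl compounds with acetonedicarboxylate or malonate donors that end in resorcinols. Ring B closes in the 6-(enolendo)-exo-trig mode, because both enolate carbons C5' and C4' end up inside the new ring, and this mode is favoured for six-membered rings. No stereocentre is created and the only one present, C1', is erased. The step needs C-acylation at C5' to win over lactonisation through the C4' enolate oxygen and over a 5-(enolexo)-exo-trig attack of C1' on the ring A benzoate: the first is undone by methoxide in methanol, and the second would turn a doubly stabilised carbanion into a non-enolisable keto ester at a carbonyl that is flanked on both sides and deactivated by the ortho phenoxide, so both remain reversible side equilibria that drain into the aromatic product. The aryloxy group is never beta to a carbanion and so cannot be expelled, and the phenoxide form of ring A resists a Smiles migration to the new C6' oxygen.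

Step 7
Reactants: 14 resorcinol from step 6
Product: 15 methyl 2-[2-(tert-butyldimethylsilyloxymethyl)-4,6-dimethoxyphenoxy]-6-hydroxy-4-methyl-5-(3-methylbut-2-enyl)benzoate
Conditions: MeI (2.2 equiv), K2CO3 (2.5 equiv), acetone, rt
Reagents that add atoms: iodomethane, CI
Why: Williamson methylation under weak base: the two ring B phenols are accessible and free of hydrogen bonding, whereas the ring A phenol at C6 is chelated to the ester carbonyl and flanked by prenyl and ester, so with a small excess of MeI at room temperature it should stay untouched.

Step 8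
Reactants: 15 silyl ether from step 7
Product: 16 methyl 6-hydroxy-2-[2-(hydroxymethyl)-4,6-dimethoxyphenoxy]-4-methyl-5-(3-methylbut-2-enyl)benzoate (target CNP0583011.0)
Conditions: Bu4NF (1.2 equiv), AcOH (1.2 equiv), THF, 0 °C to rt
Reagents that add atoms: none
Why: Fluoride-induced desilylation driven by the strong Si–F bond; the AcOH buffer keeps the medium near neutral, so methyl ester, prenyl alkene and free phenol are left alone and no strong acid ever meets the ortho-prenylphenol, which could otherwise cyclise to a chroman.

Compound list
1 | methyl 2,6-dihydroxy-4-methylbenzoate | COC(=O)c1c(O)cc(C)cc1O | starting material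
2 | prenyl bromide (1-bromo-3-methylbut-2-ene) | CC(C)=CCBr | starting material
3 | methyl 2,6-dihydroxy-4-methyl-3-(3-methylbut-2-enyl)benzoate | COC(=O)c1c(O)cc(C)c(CC=C(C)C)c1O | intermediate
4 | methyl bromoacetate | COC(=O)CBr | starting material
5 | methyl 6-hydroxy-2-(2-methoxy-2-oxoethoxy)-4-methyl-5-(3-methylbut-2-enyl)benzoate | COC(=O)COc1cc(C)c(CC=C(C)C)c(O)c1C(=O)OC | intermediate
6 | tert-butyldimethyl(prop-2-ynyloxy)silane | C#CCO[Si](C)(C)C(C)(C)C | starting material
7 | lithium acetylide of 6 | [Li]C#CCO[Si](C)(C)C(C)(C)C | intermediate
8 | lithium hemiaminal adduct of 7 and N-methoxy-N-methylacetamide (racemic) | CON(C)C(C)(O[Li])C#CCO[Si](C)(C)C(C)(C)C | intermediate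
9 | 5-(tert-butyldimethylsilyloxy)pent-3-yn-2-one | CC(=O)C#CCO[Si](C)(C)C(C)(C)C | intermediate
10 | methyl 2-{[(Z)-2-methoxy-2-(trimethylsilyloxy)ethenyl]oxy}-4-methyl-5-(3-methylbut-2-enyl)-6-(trimethylsilyloxy)benzoate | CO/C(O[Si](C)(C)C)=C/Oc1cc(C)c(CC=C(C)C)c(O[Si](C)(C)C)c1C(=O)OC | intermediate
11 | trichlorotitanium allenolate: methyl 2-{[3-(tert-butyldimethylsilyloxymethyl)-1-methoxy-1-oxo-5-(trichlorotitanyloxy)hexa-3,4-dien-2-yl]oxy}-4-methyl-5-(3-methylbut-2-enyl)-6-(trimethylsilyloxy)benzoate (racemic, allene axis undefined) | CC(O[Ti](Cl)(Cl)Cl)=C=C(CO[Si](C)(C)C(C)(C)C)C(Oc1cc(C)c(CC=C(C)C)c(O[Si](C)(C)C)c1C(=O)OC)C(=O)OC | intermediate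
12 | methyl 2-{[(Z)-3-(tert-butyldimethylsilyloxymethyl)-1-methoxy-1,5-dioxohex-3-en-2-yl]oxy}-6-hydroxy-4-methyl-5-(3-methylbut-2-enyl)benzoate (racemic at C1') | COC(=O)C(Oc1cc(C)c(CC=C(C)C)c(O)c1C(=O)OC)/C(CO[Si](C)(C)C(C)(C)C)=C\C(C)=O | intermediate
13 | methyl 2-{[2-(tert-butyldimethylsilyloxymethyl)-4,6-dioxocyclohex-2-en-1-yl]oxy}-6-hydroxy-4-methyl-5-(3-methylbut-2-enyl)benzoate (racemic at C1') | O=C1CC(=O)C=C(CO[Si](C)(C)C(C)(C)C)C1Oc1cc(C)c(CC=C(C)C)c(O)c1C(=O)OC | intermediate
14 | methyl 2-[2-(tert-butyldimethylsilyloxymethyl)-4,6-dihydroxyphenoxy]-6-hydroxy-4-methyl-5-(3-methylbut-2-enyl)benzoate | COC(=O)c1c(Oc2c(CO[Si](C)(C)C(C)(C)C)cc(O)cc2O)cc(C)c(CC=C(C)C)c1O | intermediate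
15 | methyl 2-[2-(tert-butyldimethylsilyloxymethyl)-4,6-dimethoxyphenoxy]-6-hydroxy-4-methyl-5-(3-methylbut-2-enyl)benzoate | COC(=O)c1c(Oc2c(CO[Si](C)(C)C(C)(C)C)cc(OC)cc2OC)cc(C)c(CC=C(C)C)c1O | intermediate
16 | methyl 6-hydroxy-2-[2-(hydroxymethyl)-4,6-dimethoxyphenoxy]-4-methyl-5-(3-methylbut-2-enyl)benzoate | COC(=O)c1c(Oc2c(CO)cc(OC)cc2OC)cc(C)c(CC=C(C)C)c1O | target

Total step count: 8. Longest linear sequence: 7 (steps 1, 2, 4, 5, 6, 7 and 8, starting from 1).

Steps most likely to fail

1. **Step 6 (key step).**
   - What may go wrong: three processes may consume the material faster than the slow C-acylation at C5'. They are lactonisation through the enolate oxygen, intermolecular Michael addition of the dienolate to unreacted enone, and a base-induced hydrogen shift from the silyloxymethyl carbon into the enone.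
   - Fallback: the construction of ring B on the oxygen is given up and the aryl C–O bond is made directly. It sets out from 3. Ullmann-type coupling of the less hindered phenol with commercial 2-bromo-3,5-dimethoxybenzaldehyde (CuI, N,N-dimethylglycine, Cs2CO3, dioxane, 90 °C), whose ortho formyl group activates the bromide, should give methyl 2-(2-formyl-4,6-dimethoxyphenoxy)-6-hydroxy-4-methyl-5-(3-methylbut-2-enyl)benzoate F1. Reduction of the aldehyde with NaBH4 in MeOH at 0 °C comes back to the route at target 16.

2. **Step 5.**
   - What may go wrong: addition of the ketene acetal to the ketone carbonyl instead of the alkyne, stepwise [2+2] closure of the zwitterion, or protonolysis of the ketene acetal before it reacts.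
   - Fallback: the Lewis acid chemistry is replaced by a base-catalysed Michael addition of a stabilised carbanion, which adds 1,4 by nature. This also bypasses steps 2 and 4. It sets out from 3 and 9.
   - O-alkylation of the less hindered phenol of 3 with dimethyl chloromalonate (K2CO3, acetone, rt to 40 °C) should give dimethyl 2-[3-hydroxy-2-(methoxycarbonyl)-5-methyl-4-(3-methylbut-2-enyl)phenoxy]propanedioate F2.
   - Catalytic Cs2CO3 in MeCN then adds the malonate carbon of F2 to C2' of ynone 9. This should give dimethyl 2-[(Z)-1-(tert-butyldimethylsilyloxy)-4-oxopent-2-en-2-yl]-2-[3-hydroxy-2-(methoxycarbonyl)-5-methyl-4-(3-methylbut-2-enyl)phenoxy]propanedioate F3.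
   - NaOMe (2 equiv, one being taken up by the phenol) in MeOH at 0 °C removes one methoxycarbonyl group, because the departing carbanion is the doubly stabilised C1' dienolate. An AcOH quench comes back to the route at 12.

3. **Step 1.**
   - What may go wrong: O-alkylation and a second C-alkylation compete with the single C-prenylation.
   - Fallback: the position is fixed by halogenation and the prenyl group is brought in by cross-coupling. It sets out from 1. Mono-iodination with N-iodosuccinimide (MeCN, 0 °C) at one of the two equivalent activated ring carbons should give methyl 2,6-dihydroxy-3-iodo-4-methylbenzoate F4. Stille coupling with tributyl(3-methylbut-2-enyl)stannane (Pd(PPh3)4, DMF, 80 °C) comes back to the route at 3.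

Further compounds
F1 | step 6 | methyl 2-(2-formyl-4,6-dimethoxyphenoxy)-6-hydroxy-4-methyl-5-(3-methylbut-2-enyl)benzoate | COC(=O)c1c(Oc2c(C=O)cc(OC)cc2OC)cc(C)c(CC=C(C)C)c1O
F2 | step 5 | dimethyl 2-[3-hydroxy-2-(methoxycarbonyl)-5-methyl-4-(3-methylbut-2-enyl)phenoxy]propanedioate | COC(=O)C(Oc1cc(C)c(CC=C(C)C)c(O)c1C(=O)OC)C(=O)OC
F3 | step 5 | dimethyl 2-[(Z)-1-(tert-butyldimethylsilyloxy)-4-oxopent-2-en-2-yl]-2-[3-hydroxy-2-(methoxycarbonyl)-5-methyl-4-(3-methylbut-2-enyl)phenoxy]propanedioate | COC(=O)C(Oc1cc(C)c(CC=C(C)C)c(O)c1C(=O)OC)(C(=O)OC)/C(CO[Si](C)(C)C(C)(C)C)=C\C(C)=O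
F4 | step 1 | methyl 2,6-dihydroxy-3-iodo-4-methylbenzoate | COC(=O)c1c(O)cc(C)c(I)c1O
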